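**Plan**

- Retrosynthesis: the methine C3 is excised first (cuts C2–C3 and C3–C4), which contracts the enone ring to the C2=C4 silyl enol ether of a norbornanone. Then the C4–styryl bond (cross-coupling), the C7–aryl bond (decarboxylative arylation) and last C1–C7 and C5–C6 (Diels–Alder) are cut.
- Forward: a Diels–Alder reaction of a 2-siloxycyclopentadienone ketal with a cinnamoyl imide builds the cyclopentane ring C1–C7–C6–C5–C8 as a norbornene. Oxygen is then put on C2, the C7 aryl and C4 styryl groups are attached, and a cyclopropanation/ring-opening pair inserts C3 and so creates the six-membered enone ring C1–C2–C3–C4–C5–C8.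
- Enabling feature: C2 (carbonyl) and C4 (styryl carbon) are each flanked by a bridgehead (C1, C5) that cannot enolise, so the norbornanone lacking C3 has only one enol ether, C2=C4. The cyclopropane fused there carries an oxygen donor on C2 and the radical-stabilising styryl group on C4, and can open only at the old C2–C4 bond.
- Stereochemistry: the (S)-4-benzyl-oxazolidinone auxiliary sets the absolute configuration in the endo Diels–Alder step (C1, C5, exo aryl at C6, endo acyl at C7). The C7 aryl group then replaces the carboxyl group on the endo face, trans to the C6 aryl group. C1 and C5 are bridgeheads and cannot epimerise.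

Key step: step 11

Remark: locants C1–C8 in the plan and Why lines are those of the target core (C2 enone C=O, C3 =CH, C4 styryl carbon, C6 exo 3,5-dioxygenated aryl, C7 endo 3,4-dioxygenated aryl, C8 bridging C=O; endo = towards the longer bridge). Norbornane names use their own numbering, in which C2/C3 are target C2/C4, C5 is target C6 and C6 is target C7; the SMILES fix the absolute configuration.

**Route**

Step 1
Reactants: 1 (E)-3-(3,5-dimethoxyphenyl)prop-2-enoic acid; 2 (S)-4-benzyl-1,3-oxazolidin-2-one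
Product: 4 (S)-4-benzyl-3-[(E)-3-(3,5-dimethoxyphenyl)prop-2-enoyl]-1,3-oxazolidin-2-one, via mixed pivalic anhydride 3 (not isolated)
Conditions: t-BuCOCl, Et3N, THF, −20 °C; then LiCl, 2, −20 °C → rt
Reagents that add atoms: none
Why: N-acylation of the oxazolidinone by the mixed pivalic anhydride (LiCl-assisted imide formation) is a standard route to N-enoyl imides and should leave the E double bond untouched.

Step 2
Reactants: 5 1,4-dioxaspiro[4.4]non-6-ene
Product: 6 1,4-dioxaspiro[4.4]non-6-en-8-one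
Conditions: Rh2(cap)4 (cap = caprolactamate, 1 mol %), t-BuOOH, K2CO3, CH2Cl2, rt
Reagents that add atoms: tert-butyl hydroperoxide, CC(C)(C)OO
Why: dirhodium-catalysed allylic C–H oxidation should convert the only allylic CH2 group into the enone carbonyl, because the other allylic position is the fully substituted ketal carbon and the ketal-flanked end of the allyl radical is the more hindered one.

Step 3
Reactants: 6 1,4-dioxaspiro[4.4]non-6-en-8-one
Product: 7 tert-butyl(1,4-dioxaspiro[4.4]nona-6,8-dien-7-yloxy)dimethylsilane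
Conditions: lithium diisopropylamide, THF, −78 °C; then TBSCl, DMPU, −78 → 0 °C; used at once
Reagents that add atoms: tert-butyldimethylsilyl chloride, CC(C)(C)[Si](C)(C)Cl
Why: kinetic deprotonation at the only α' CH2 group and O-silylation (cross-conjugated silyl dienol ether formation) should give the 2-siloxycyclopentadiene, whose spiro ketal carbon bears no hydrogen and so cannot undergo 1,5-hydrogen shifts.

Step 4
Reactants: 4 (S)-4-benzyl-3-[(E)-3-(3,5-dimethoxyphenyl)prop-2-enoyl]-1,3-oxazolidin-2-one; 7 tert-butyl(1,4-dioxaspiro[4.4]nona-6,8-dien-7-yloxy)dimethylsilane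
Product: 8 (S)-4-benzyl-3-{[3-(tert-butyldimethylsilyloxy)-5-exo-(3,5-dimethoxyphenyl)spiro[bicyclo[2.2.1]hept-2-ene-7,2'-[1,3]dioxolan]-6-endo-yl]carbonyl}-1,3-oxazolidin-2-one
Conditions: Et2AlCl (1.4 equiv), CH2Cl2, −78 → −20 °C
Reagents that add atoms: none
Why: Lewis-acid-promoted auxiliary-controlled Diels–Alder reaction of the chelated s-cis N-enoyl oxazolidinone, in which the diene should add to the alkene face opposite the benzyl group (absolute configuration of both bridgeheads, C6 and C7), the endo rule should place the acyl group endo and the aryl group exo, and the siloxy group should direct the aryl-bearing carbon to the diene terminus next to the siloxy carbon.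

Step 5
Reactants: 8 (the Diels–Alder adduct)
Product: 9 (S)-4-benzyl-3-{[2-exo-(tert-butyldimethylsilyloxy)-5-exo-(3,5-dimethoxyphenyl)-3-oxospiro[bicyclo[2.2.1]heptane-7,2'-[1,3]dioxolan]-6-endo-yl]carbonyl}-1,3-oxazolidin-2-one
Conditions: mCPBA (1.05 equiv), NaHCO3, CH2Cl2, 0 °C
Reagents that add atoms: meta-chloroperoxybenzoic acid, OOC(=O)c1cccc(Cl)c1
Why: Rubottom oxidation, in which epoxidation of the silyl enol ether on the exo face (the endo face is covered by the endo acyl group) and 1,4-silyl shift should place the oxygen on C2 as an exo silyl ether, a stereocentre that is erased again in step 8.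

Step 6
Reactants: 9 (the α-silyloxy ketone imide)
Product: 10 2-exo-(tert-butyldimethylsilyloxy)-5-exo-(3,5-dimethoxyphenyl)-3-oxospiro[bicyclo[2.2.1]heptane-7,2'-[1,3]dioxolane]-6-endo-carboxylic acid
Conditions: LiOH, H2O2, THF/H2O, 0 °C; then Na2SO3; then HCl to pH 3
Reagents that add atoms: hydrogen peroxide, OO
Why: hydroperoxide cleavage of the N-acyl oxazolidinone is selective for the exocyclic carbonyl and should release the acid without epimerisation at the carboxyl-bearing carbon while returning the auxiliary.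

Step 7
Reactants: 10 (the endo carboxylic acid); 11 4-bromo-1,2-dimethoxybenzene
Product: 14 2-exo-(tert-butyldimethylsilyloxy)-6-endo-(3,4-dimethoxyphenyl)-5-exo-(3,5-dimethoxyphenyl)spiro[bicyclo[2.2.1]heptane-7,2'-[1,3]dioxolan]-3-one, via phthalimidoyl ester 12 (not isolated), via arylzinc chloride 13 (not isolated)
Conditions: N-hydroxyphthalimide, N,N'-diisopropylcarbodiimide, CH2Cl2, rt; then 13 (from 11: Mg, LiCl, THF; then ZnCl2), NiCl2(dme) (20 mol %), 4,4'-di-tert-butyl-2,2'-bipyridine, THF/DMF, rt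
Reagents that add atoms: none
Why: nickel-catalysed decarboxylative Negishi-type arylation of the redox-active ester, in which the secondary C7 radical should be captured by the aryl-nickel species on the endo face, anti to the neighbouring exo aryl group and away from the dioxolane oxygen that overhangs the exo face, so that the new aryl group ends endo and trans to its neighbour.

Step 8
Reactants: 14 (the diaryl α-silyloxy ketone)
Product: 15 2-(tert-butyldimethylsilyloxy)-6-endo-(3,4-dimethoxyphenyl)-5-exo-(3,5-dimethoxyphenyl)spiro[bicyclo[2.2.1]hept-2-ene-7,2'-[1,3]dioxolan]-3-yl trifluoromethanesulfonate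
Conditions: KN(SiMe3)2, THF, −78 °C; then PhNTf2, −78 → 0 °C
Reagents that add atoms: N-phenylbis(trifluoromethanesulfonimide), O=S(=O)(N(c1ccccc1)S(=O)(=O)C(F)(F)F)C(F)(F)F
Why: enol triflate formation is regiochemically unambiguous because the ketone can enolise only towards the silyloxy carbon (its other α-carbon is a bridgehead), so deprotonation and O-triflation should give one tetrasubstituted enol triflate.

Step 9
Reactants: 16 4-ethynyl-1,2-dimethoxybenzene
Product: 17 2-[(E)-2-(3,4-dimethoxyphenyl)ethenyl]-4,4,5,5-tetramethyl-1,3,2-dioxaborolane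
Conditions: pinacolborane, Cp2ZrHCl (5 mol %), Et3N (10 mol %), neat, 60 °C
Reagents that add atoms: pinacolborane, [H]B1OC(C)(C)C(C)(C)O1
Why: zirconium-catalysed syn hydroboration of the terminal alkyne should give the E-alkenylboronate with boron on the terminal carbon.

Step 10
Reactants: 15 (the enol triflate); 17 (the E-alkenylboronate)
Product: 18 tert-butyl{[6-endo-(3,4-dimethoxyphenyl)-3-[(E)-2-(3,4-dimethoxyphenyl)ethenyl]-5-exo-(3,5-dimethoxyphenyl)spiro[bicyclo[2.2.1]hept-2-ene-7,2'-[1,3]dioxolan]-2-yl]oxy}dimethylsilane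
Conditions: Pd(PPh3)4 (5 mol %), K3PO4, 1,4-dioxane, 70 °C
Reagents that add atoms: none
Why: Suzuki–Miyaura cross-coupling of the enol triflate with the alkenylboronate proceeds with retention of the E geometry, and the phosphate base in dioxane should spare the silyl enol ether.

Step 11
Reactants: 18 (the silyl dienol ether)
Product: 19 tert-butyl{[7-endo-(3,4-dimethoxyphenyl)-4-[(E)-2-(3,4-dimethoxyphenyl)ethenyl]-6-exo-(3,5-dimethoxyphenyl)spiro[tricyclo[3.2.1.0(2,4)]octane-8,2'-[1,3]dioxolan]-2-yl]oxy}dimethylsilane (cyclopropane CH2 on the exo face)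
Conditions: Et2Zn, CH2I2, CH2Cl2, 0 °C → rt
Reagents that add atoms: diiodomethane, ICI
Why: The zinc carbenoid EtZnCH2I transfers a methylene group to the C2=C4 silyl enol ether through the concerted butterfly transition state of the Simmons–Smith reaction (Furukawa variant), so that the new carbon C3 becomes bonded to the oxygen-bearing carbon C2 and to C4 in one event; the closest known reaction type is the cyclopropanation of cyclic silyl enol ethers that opens an Ito–Saegusa one-carbon ring expansion. The ring closed is the three-membered ring C2–C3–C4, formed by a stereospecific syn [2+1] addition in which the C2–C3 and C3–C4 bonds form together. The two new stereocentres C2 and C4 are set by approach on the exo face, which the norbornene skeleton favours, which the dioxolane oxygen above this bridge can assist by binding zinc, and which the endo aryl group on C7 enforces by screening the other face; both centres are flattened again in step 12, so only the cis fusion matters. The step needs chemoselectivity for the enol ether double bond over the styryl double bond, and this is secured by the oxygen donor and the strain of the tetrasubstituted norbornene alkene, which make it the most nucleophilic π bond towards the electrophilic carbenoid. The cyclopropane stores the strain that, with the siloxy donor on C2 and the styryl group on C4, drives cleavage of the old C2–C4 bond in the next step and turns the bicyclo[2.2.1]heptane into the bicyclo[3.2.1]octene core.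

Step 12
Reactants: 19 (the siloxycyclopropane)
Product: 21 7-endo-(3,4-dimethoxyphenyl)-4-[(E)-2-(3,4-dimethoxyphenyl)ethenyl]-6-exo-(3,5-dimethoxyphenyl)spiro[bicyclo[3.2.1]oct-3-ene-8,2'-[1,3]dioxolan]-2-one, via chloro ketone 20 (not isolated)
Conditions: FeCl3 (2.2 equiv), DMF, 0 °C → rt; then NaOAc, MeOH, 60 °C
Reagents that add atoms: none
Why: Ito–Saegusa ring expansion, in which one-electron oxidation by iron trichloride gives the cyclopropyloxy radical, β-scission of the internal C2–C4 bond gives the tertiary radical stabilised by the styryl group, and chlorine transfer followed by acetate-induced dehydrochlorination should leave the C2 ketone conjugated with the new C3=C4 double bond.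

Step 13
Reactants: 21 (the hexamethyl ether ketal of the target)
Product: 22 jezonodione, (1S,5R,6R,7R)-7-(3,4-dihydroxyphenyl)-4-[(E)-2-(3,4-dihydroxyphenyl)ethenyl]-6-(3,5-dihydroxyphenyl)bicyclo[3.2.1]oct-3-ene-2,8-dione
Conditions: BBr3 (excess), CH2Cl2, −78 → 0 °C; then H2O
Reagents that add atoms: water, O
Why: Lewis-acid ether cleavage with BBr3 should remove the six methyl ethers and the dioxolane in one operation, and no stereocentre is at risk because the bridgehead hydrogens next to the carbonyls cannot be lost through a bridgehead enol.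

**Compound list**

1 | (E)-3-(3,5-dimethoxyphenyl)prop-2-enoic acid | COc1cc(/C=C/C(=O)O)cc(OC)c1 | starting material
2 | (S)-4-benzyl-1,3-oxazolidin-2-one | O=C1N[C@@H](Cc2ccccc2)CO1 | starting material
3 | (E)-3-(3,5-dimethoxyphenyl)prop-2-enoic 2,2-dimethylpropanoic anhydride | COc1cc(/C=C/C(=O)OC(=O)C(C)(C)C)cc(OC)c1 | intermediate
4 | (S)-4-benzyl-3-[(E)-3-(3,5-dimethoxyphenyl)prop-2-enoyl]-1,3-oxazolidin-2-one | COc1cc(/C=C/C(=O)N2C(=O)OC[C@@H]2Cc2ccccc2)cc(OC)c1 | intermediate
5 | 1,4-dioxaspiro[4.4]non-6-ene | C1=CC2(CC1)OCCO2 | starting material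
6 | 1,4-dioxaspiro[4.4]non-6-en-8-one | O=C1C=CC2(C1)OCCO2 | intermediate
7 | tert-butyl(1,4-dioxaspiro[4.4]nona-6,8-dien-7-yloxy)dimethylsilane | CC(C)(C)[Si](C)(C)OC1=CC2(C=C1)OCCO2 | intermediate
8 | (S)-4-benzyl-3-{[3-(tert-butyldimethylsilyloxy)-5-exo-(3,5-dimethoxyphenyl)spiro[bicyclo[2.2.1]hept-2-ene-7,2'-[1,3]dioxolan]-6-endo-yl]carbonyl}-1,3-oxazolidin-2-one | C1=C(O[Si](C)(C)C(C)(C)C)[C@@H]2C3(OCCO3)[C@H]1[C@H](C(=O)N4C(=O)OC[C@@H]4Cc4ccccc4)[C@H]2c1cc(OC)cc(OC)c1 | intermediate
9 | (S)-4-benzyl-3-{[2-exo-(tert-butyldimethylsilyloxy)-5-exo-(3,5-dimethoxyphenyl)-3-oxospiro[bicyclo[2.2.1]heptane-7,2'-[1,3]dioxolan]-6-endo-yl]carbonyl}-1,3-oxazolidin-2-one | [C@@H]1(O[Si](C)(C)C(C)(C)C)C(=O)[C@@H]2C3(OCCO3)[C@H]1[C@H](C(=O)N4C(=O)OC[C@@H]4Cc4ccccc4)[C@H]2c1cc(OC)cc(OC)c1 | intermediate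
10 | 2-exo-(tert-butyldimethylsilyloxy)-5-exo-(3,5-dimethoxyphenyl)-3-oxospiro[bicyclo[2.2.1]heptane-7,2'-[1,3]dioxolane]-6-endo-carboxylic acid | [C@@H]1(O[Si](C)(C)C(C)(C)C)C(=O)[C@@H]2C3(OCCO3)[C@H]1[C@H](C(=O)O)[C@H]2c1cc(OC)cc(OC)c1 | intermediate
11 | 4-bromo-1,2-dimethoxybenzene | COc1ccc(Br)cc1OC | starting material
12 | 1,3-dioxoisoindolin-2-yl ester of acid 10 | [C@@H]1(O[Si](C)(C)C(C)(C)C)C(=O)[C@@H]2C3(OCCO3)[C@H]1[C@H](C(=O)ON4C(=O)c5ccccc5C4=O)[C@H]2c1cc(OC)cc(OC)c1 | intermediate
13 | chloro(3,4-dimethoxyphenyl)zinc | COc1ccc([Zn]Cl)cc1OC | intermediate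
14 | 2-exo-(tert-butyldimethylsilyloxy)-6-endo-(3,4-dimethoxyphenyl)-5-exo-(3,5-dimethoxyphenyl)spiro[bicyclo[2.2.1]heptane-7,2'-[1,3]dioxolan]-3-one | [C@@H]1(O[Si](C)(C)C(C)(C)C)C(=O)[C@@H]2C3(OCCO3)[C@H]1[C@H](c4ccc(OC)c(OC)c4)[C@H]2c1cc(OC)cc(OC)c1 | intermediate
15 | 2-(tert-butyldimethylsilyloxy)-6-endo-(3,4-dimethoxyphenyl)-5-exo-(3,5-dimethoxyphenyl)spiro[bicyclo[2.2.1]hept-2-ene-7,2'-[1,3]dioxolan]-3-yl trifluoromethanesulfonate | C1(O[Si](C)(C)C(C)(C)C)=C(OS(=O)(=O)C(F)(F)F)[C@@H]2C3(OCCO3)[C@H]1[C@H](c4ccc(OC)c(OC)c4)[C@H]2c1cc(OC)cc(OC)c1 | intermediate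
16 | 4-ethynyl-1,2-dimethoxybenzene | C#Cc1ccc(OC)c(OC)c1 | starting material
17 | 2-[(E)-2-(3,4-dimethoxyphenyl)ethenyl]-4,4,5,5-tetramethyl-1,3,2-dioxaborolane | COc1ccc(/C=C/B2OC(C)(C)C(C)(C)O2)cc1OC | intermediate
18 | tert-butyl{[6-endo-(3,4-dimethoxyphenyl)-3-[(E)-2-(3,4-dimethoxyphenyl)ethenyl]-5-exo-(3,5-dimethoxyphenyl)spiro[bicyclo[2.2.1]hept-2-ene-7,2'-[1,3]dioxolan]-2-yl]oxy}dimethylsilane | C1(O[Si](C)(C)C(C)(C)C)=C(/C=C/c4ccc(OC)c(OC)c4)[C@@H]2C3(OCCO3)[C@H]1[C@H](c4ccc(OC)c(OC)c4)[C@H]2c1cc(OC)cc(OC)c1 | intermediate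
19 | tert-butyl{[7-endo-(3,4-dimethoxyphenyl)-4-[(E)-2-(3,4-dimethoxyphenyl)ethenyl]-6-exo-(3,5-dimethoxyphenyl)spiro[tricyclo[3.2.1.0(2,4)]octane-8,2'-[1,3]dioxolan]-2-yl]oxy}dimethylsilane (C3 exo) | [C@]12(O[Si](C)(C)C(C)(C)C)C[C@]2(/C=C/c4ccc(OC)c(OC)c4)[C@@H]3C4(OCCO4)[C@H]1[C@H](c4ccc(OC)c(OC)c4)[C@H]3c1cc(OC)cc(OC)c1 | intermediate
20 | 4-chloro-7-endo-(3,4-dimethoxyphenyl)-4-[(E)-2-(3,4-dimethoxyphenyl)ethenyl]-6-exo-(3,5-dimethoxyphenyl)spiro[bicyclo[3.2.1]octane-8,2'-[1,3]dioxolan]-2-one (both C4 epimers) | O=C1CC(Cl)(/C=C/c4ccc(OC)c(OC)c4)[C@@H]2C3(OCCO3)[C@H]1[C@H](c4ccc(OC)c(OC)c4)[C@H]2c1cc(OC)cc(OC)c1 | intermediate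
21 | 7-endo-(3,4-dimethoxyphenyl)-4-[(E)-2-(3,4-dimethoxyphenyl)ethenyl]-6-exo-(3,5-dimethoxyphenyl)spiro[bicyclo[3.2.1]oct-3-ene-8,2'-[1,3]dioxolan]-2-one | O=C1C=C(/C=C/c4ccc(OC)c(OC)c4)[C@@H]2C3(OCCO3)[C@H]1[C@H](c4ccc(OC)c(OC)c4)[C@H]2c1cc(OC)cc(OC)c1 | intermediate
22 | jezonodione, (1S,5R,6R,7R)-7-(3,4-dihydroxyphenyl)-4-[(E)-2-(3,4-dihydroxyphenyl)ethenyl]-6-(3,5-dihydroxyphenyl)bicyclo[3.2.1]oct-3-ene-2,8-dione (6-exo, 7-endo) | O=C1C=C(/C=C/c2ccc(O)c(O)c2)[C@@H]2C(=O)[C@H]1[C@H](c1ccc(O)c(O)c1)[C@H]2c1cc(O)cc(O)c1 | target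

**Count and risks**

Total step count: 13. Longest linear sequence: 11 steps (5 → 6 → 7 → 8 → 9 → 10 → 14 → 15 → 18 → 19 → 21 → 22).

Step 4 (Diels–Alder reaction). What may go wrong: dimerisation or Lewis-acid-induced decomposition of the siloxy diene before it is consumed, and erosion of endo or facial selectivity with this hindered diene. The fallback sets out from enone 6 and imide 4, and avoids the free diene and the Lewis acid. Deprotonation of 6 with lithium diisopropylamide in THF at −78 °C should give the cross-conjugated lithium dienolate F1. Addition of 4 should then start an anionic double Michael reaction: the α' carbon of the dienolate adds to the β-carbon of the imide, and the imide enolate closes on the enone, with the auxiliary still directing the face. This should give the lithium enolate F2 of the norbornanone, which is silylated in the same flask with TBSCl. The fallback comes back to the route at compound 8.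

Step 7 (decarboxylative arylation). What may go wrong: loss of facial control when the planar radical is captured (aryl group delivered exo, cis to its neighbour), and slow coupling at the hindered endo site with reduction of the radical instead. The fallback sets out from acid 10 and builds the aryl ring on the carboxyl carbon, so that no bond to the stereocentre is broken. Ethanethiol and N,N'-dicyclohexylcarbodiimide should give the S-ethyl thioester F3. Fukuyama reduction (Et3SiH, Pd/C) should give the aldehyde F4. Ohira–Bestmann homologation (dimethyl (1-diazo-2-oxopropyl)phosphonate, K2CO3, MeOH) should give the terminal alkyne F5. A cobalt-catalysed [4+2] cycloaddition with 2,3-dimethoxybuta-1,3-diene (CoBr2(dppe), Zn, ZnI2, CH2Cl2) should give the cyclohexa-1,4-diene F6, which DDQ should aromatise to the 3,4-dimethoxyphenyl ring. The fallback comes back to the route at compound 14.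

Step 12 (oxidative ring expansion). What may go wrong: over-oxidation or chlorination of the electron-rich styryl unit by the iron salt, and slow cleavage of the hindered silyl ether, so that the cyclopropane is consumed unselectively. The fallback sets out from siloxycyclopropane 19 and opens the ring without an oxidant. Fluoride (Bu4NF buffered with AcOH, THF, 0 °C) should liberate the cyclopropanolate, which should open at the same C2–C4 bond to the styryl-stabilised carbanion and be protonated to the ring-expanded ketone F7. Dehydrogenation of F7 with DDQ in dioxane should then introduce the C3=C4 double bond. The fallback comes back to the route at compound 21.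

**Further compounds**

F1 | step 4 | lithium 1,4-dioxaspiro[4.4]nona-6,8-dien-7-olate | [Li+].[O-]C1=CC2(C=C1)OCCO2
F2 | step 4 | lithium enolate of (S)-4-benzyl-3-{[5-exo-(3,5-dimethoxyphenyl)-3-oxospiro[bicyclo[2.2.1]heptane-7,2'-[1,3]dioxolan]-6-endo-yl]carbonyl}-1,3-oxazolidin-2-one | C1=C([O-])[C@@H]2C3(OCCO3)[C@H]1[C@H](C(=O)N4C(=O)OC[C@@H]4Cc4ccccc4)[C@H]2c1cc(OC)cc(OC)c1.[Li+]
F3 | step 7 | S-ethyl 2-exo-(tert-butyldimethylsilyloxy)-5-exo-(3,5-dimethoxyphenyl)-3-oxospiro[bicyclo[2.2.1]heptane-7,2'-[1,3]dioxolane]-6-endo-carbothioate | [C@@H]1(O[Si](C)(C)C(C)(C)C)C(=O)[C@@H]2C3(OCCO3)[C@H]1[C@H](C(=O)SCC)[C@H]2c1cc(OC)cc(OC)c1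
F4 | step 7 | 2-exo-(tert-butyldimethylsilyloxy)-5-exo-(3,5-dimethoxyphenyl)-3-oxospiro[bicyclo[2.2.1]heptane-7,2'-[1,3]dioxolane]-6-endo-carbaldehyde | [C@@H]1(O[Si](C)(C)C(C)(C)C)C(=O)[C@@H]2C3(OCCO3)[C@H]1[C@H](C=O)[C@H]2c1cc(OC)cc(OC)c1
F5 | step 7 | 2-exo-(tert-butyldimethylsilyloxy)-5-exo-(3,5-dimethoxyphenyl)-6-endo-ethynylspiro[bicyclo[2.2.1]heptane-7,2'-[1,3]dioxolan]-3-one | [C@@H]1(O[Si](C)(C)C(C)(C)C)C(=O)[C@@H]2C3(OCCO3)[C@H]1[C@H](C#C)[C@H]2c1cc(OC)cc(OC)c1
F6 | step 7 | 2-exo-(tert-butyldimethylsilyloxy)-6-endo-(4,5-dimethoxycyclohexa-1,4-dien-1-yl)-5-exo-(3,5-dimethoxyphenyl)spiro[bicyclo[2.2.1]heptane-7,2'-[1,3]dioxolan]-3-one | [C@@H]1(O[Si](C)(C)C(C)(C)C)C(=O)[C@@H]2C3(OCCO3)[C@H]1[C@H](C4=CCC(OC)=C(OC)C4)[C@H]2c1cc(OC)cc(OC)c1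
F7 | step 12 | 7-endo-(3,4-dimethoxyphenyl)-4-[(E)-2-(3,4-dimethoxyphenyl)ethenyl]-6-exo-(3,5-dimethoxyphenyl)spiro[bicyclo[3.2.1]octane-8,2'-[1,3]dioxolan]-2-one (both C4 epimers) | O=C1CC(/C=C/c4ccc(OC)c(OC)c4)[C@@H]2C3(OCCO3)[C@H]1[C@H](c4ccc(OC)c(OC)c4)[C@H]2c1cc(OC)cc(OC)c1
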